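## The problem

The target is an unbranched C25 chain that ends on one side in a (5Z)-5-ylidene-4-hydroxy-3-methylfuran-2(5H)-one (a tetronic acid, atoms O1 and C2 to C5) and on the other in two furans joined through one CH2 group. The chain carbons are numbered C6 to C14 from the ylidene carbon to ring A, the 2,4-disubstituted furan; ring B is the 3-furyl ring. No ring is fused or bridged, so the task is chain construction: sp3–sp2 bonds at C8–C9 and C14–ring A, and three alkenes, Z at C5=C6, E at C9=C10 and E at the trisubstituted C11=C12. There is one stereocentre, C7 (S), between the ylidene carbon and the skipped diene. Nothing in the molecule can induce it, so it must come from the chiral pool; it controls nothing itself, but it sits next to a carbonyl or a conjugated alkyne in every late intermediate and can be lost by deprotonation. The tetronic acid is a strong, chelating acid best made last. The furans, and above all the furan–CH2–furan unit, do not tolerate strong acid, electrophilic halogen, peracids or a cationic centre at the bridge. The enabling feature is that the bridge carbon joins C2 of ring A (α to oxygen) to C3 of ring B (β to oxygen), and C2 of ring A is the only unhindered α-position of a 3-alkylfuran. Boron can therefore be placed there by C–H borylation, and a one-carbon insertion into that C–B bond gives a furylmethyl boronate ready for coupling with 3-bromofuran 1, the same building block from which ring A is made.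

## Retrosynthesis

**Tetronic acid (C2–C3 and O1–C5).** Target 25 is cut back to ynone 23. Carboxylation of the ethyl ketone gives β-keto carboxylate 24, whose oxygen closes 5-exo-dig onto the alkyne. Against an aldol condensation of a preformed tetronate, this cut builds ring and Z-alkene in one catalytic step with no protecting group. The forward reaction must carboxylate at the ketone α-carbon and leave C7 untouched.

**Acyl group (C4–C5).** Ynone 23 comes from terminal alkyne 20 and amide 21. The precursor is simpler by the whole head group, and the reaction only needs the acetylide 22 to add once.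

**Alkyne carbon (C5–C6).** Alkyne 20 is traced to methyl ester 18 by reduction to aldehyde 19 and one-carbon homologation in the same flask. This keeps the C7 centre next to a carbonyl for one telescoped operation only.

**C8–C9.** Ester 18 is cut between sp3 C8 and sp2 C9 into dienyl iodide 14 and iodo ester 16, joined through alkylzinc 17. Iodo ester 16 is one step from hydroxy ester 15, whereas an alkyl iodide already carrying the alkyne would need five or six steps. The coupling must keep both alkene geometries and the configuration α to the ester.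

**C9=C10 and the masked aldehyde.** Iodide 14 comes from enal 13 by one-carbon iodo-olefination, and 13 from dimethyl acetal 12. The acetal carries the aldehyde oxidation level through the key step, so no redox or silyl steps are needed around it.

**Bridge (ring A C2–CH2 and CH2–ring B C3), the key step.** Bis-furan 12 is cut at both bonds of the bridge carbon into boronate 8, bromochloromethane 9 and 3-bromofuran 1. Ate complex 10 and furylmethyl boronate 11 are in-flask intermediates. Against a furylmethyl halide, carbinol or cation, this cut makes the bridge under basic conditions only. The reaction needs a single CH2 insertion and a coupling faster than loss of boron.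

**C–B bond.** Boronate 8 comes from 3-alkylfuran 6 and diboron 7. The precursor loses only boron, and the step must choose the α-position remote from the chain.

**Chain (C11=C12 and C14–ring A).** Acetal 6 comes from enal 5, made from aldehyde 3 and formyl ylide 4, which sets the E trisubstituted alkene and delivers the aldehyde in one step. Aldehyde 3 comes from 1 and allyl alcohol 2 by arylation with transposition of the alcohol to the carbonyl.

## Roads not taken

Alternative 1: The lactone is cut at O1–C2 with formation of C5=C6. Pb(OAc)4 would convert tertiary cyclobutenol A2 into an oxygen-centred intermediate, the strained acyl–carbinol bond would break, oxygen would close onto the acyl carbon and loss of the C6 proton would give Z-ylidene methyl tetronate A1. Ring and alkene arise together, and C7 never sits next to an enolisable carbonyl or ynone; on this point the road is safer than the carboxylative cyclisation of 23. Its weak points are stoichiometric lead, competition between acetate capture at C5 and proton loss, and the distance still to go. A1 ends at C8 as a silyl ether, so deprotection, activation, an sp3–sp2 coupling and a late O-demethylation beside the bis-furan would follow, and the furan end is not addressed at all. The chosen plan sets against it a head group made in one catalytic step from an unprotected ynone, and a shorter sequence.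

Alternative 2: The trisubstituted alkene is cut at C11–CH3 and C12–C13. Me3Al with Cp2ZrCl2 would add methyl and aluminium syn across terminal enyne A4, and the alkenylalanate formed with n-BuLi would open oxirane A5 to give dienynol A3. Two bonds form in one flask, and the E geometry at C11=C12 follows from the syn addition. This is better than a Wittig reaction, which may leave some Z isomer to remove. Weak points are the excess pyrophoric alane, the need for the silylalkyne and the conjugated alkene to stay inert, and the usually modest epoxide opening. A3 also ends in a primary alcohol, so ring A must still be attached by an sp3–sp2 coupling and functionalised at its α-position afterwards, with the whole chain at risk. The chosen plan sets against it an alkene made together with the aldehyde needed next (3 to 5), and furan chemistry done early on simple compounds.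

Alternative 3: Ring A is cut at its O1–C2 bond. Divalent palladium (PdI2 with KI) would let the hydroxyl of (Z)-enynol A7 add 5-exo-dig to the alkyne, and aromatisation would turn the far alkyne carbon into the bridge, giving bis-furan A6. The 2,4-pattern is fixed by construction, with no question of site selectivity, and no organolithium or boron reagent is needed. In certainty of the substitution pattern this road is better than C–H borylation of 6. Its weak points are the stereodefined Z-enynol, which needs its own multistep synthesis from a volatile 3-furyl alkyne, and the butenyl terminus of A6, from which C11=C12 and the rest must still be built. The chosen plan sets against it that both rings come from 1 and the bridge carbon from 9, that 12 is reached in five steps, and that a blocking-group fallback exists for the borylation.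

Key step: step 5

Assumption: the target is written as the 4-hydroxy enol tautomer of the tetronic acid, the form expected to predominate.

## Route

Step 1
Reactants: 1 3-bromofuran; 2 prop-2-en-1-ol (allyl alcohol)
Product: 3 3-(furan-3-yl)propanal
Conditions: Pd(OAc)2 (cat.), Bu4NCl, NaHCO3, DMF, 70 °C, sealed vessel
Reagents that add atoms: none
Why: Heck reaction under ligand-free phase-transfer conditions: the furylpalladium species adds to the terminal alkene carbon and β-hydride elimination toward the carbinol carbon gives the enol and hence the aldehyde.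

Step 2
Reactants: 3 3-(furan-3-yl)propanal; 4 2-(triphenylphosphoranylidene)propanal
Product: 5 (2E)-5-(furan-3-yl)-2-methylpent-2-enal
Conditions: toluene, 90 °C
Reagents that add atoms: none
Why: Wittig reaction of a stabilised ylide, which should give the E trisubstituted enal; the α-methyl enal is far less electrophilic than aldehyde 3, so a second olefination should not compete.

Step 3
Reactants: 5 (2E)-5-(furan-3-yl)-2-methylpent-2-enal
Product: 6 3-[(3E)-5,5-dimethoxy-4-methylpent-3-en-1-yl]furan
Conditions: HC(OMe)3, MeOH, PPTS (cat.), rt; then Et3N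
Reagents that add atoms: trimethyl orthoformate COC(OC)OC; methanol CO
Why: Acid-catalysed acetalisation with the orthoformate as water scavenger; methanol traps the allylic oxocarbenium ion far faster than the furan can, and the acetal masks the aldehyde against borane, n-BuLi and the carbenoid.

Step 4
Reactants: 6 3-[(3E)-5,5-dimethoxy-4-methylpent-3-en-1-yl]furan; 7 bis(pinacolato)diboron
Product: 8 2-{4-[(3E)-5,5-dimethoxy-4-methylpent-3-en-1-yl]furan-2-yl}-4,4,5,5-tetramethyl-1,3,2-dioxaborolane
Conditions: [Ir(OMe)(cod)]2 (1.5 mol%), 4,4'-di-tert-butyl-2,2'-bipyridine (3 mol%), B2pin2 (0.55 equiv), hexane, rt; filtration through Et3N-deactivated silica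
Reagents that add atoms: none
Why: Iridium-catalysed C–H borylation: the crowded tris(boryl)iridium catalyst activates furan α-C–H bonds and should choose the α-position remote from the chain over the one flanked by it; keeping the diboron limiting guards against 2,5-diborylation.

Step 5
Reactants: 8 2-{4-[(3E)-5,5-dimethoxy-4-methylpent-3-en-1-yl]furan-2-yl}-4,4,5,5-tetramethyl-1,3,2-dioxaborolane; 9 bromochloromethane; 1 3-bromofuran
Product: 12 4-[(3E)-5,5-dimethoxy-4-methylpent-3-en-1-yl]-2-(furan-3-ylmethyl)furan, via lithium chloromethyl borate complex 10 (not isolated), via furylmethyl pinacol boronate 11 (not isolated)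
Conditions: BrCH2Cl (1.2 equiv), n-BuLi (1.1 equiv), THF, −78 °C to rt; then 3-bromofuran, Pd(dppf)Cl2 (5 mol%), aqueous K3PO4, 65 °C
Reagents that add atoms: none
Why: Proposed new method: n-BuLi exchanges with the bromine of 9 faster than it adds to boron, the LiCH2Cl so formed is trapped at −78 °C by the boron of 8 as ate complex 10, and on warming the furyl carbon migrates from boron to carbon with loss of chloride (Matteson-type 1,2-metallate shift), forming the ring A C2–CH2 bond and leaving boron on the new methylene carbon of 11. Without isolation, zerovalent palladium from Pd(dppf)Cl2 inserts into the C3–Br bond of 1, and phosphate-assisted transmetalation of the primary boronate followed by reductive elimination forms the CH2–ring B C3 bond (Suzuki–Miyaura coupling of a benzylic-type boronic ester). The closest known reactions are the homologation of aryl and heteroaryl pinacol boronates with LiCH2Cl made in situ and the coupling of primary benzylic pinacol boronates with heteroaryl bromides; new is their union in one flask on a 2-furyl boronate, whose homologation product is an unusually labile furfuryl-type boronate. No ring closes and no stereocentre is formed. The step needs a single insertion, which should hold because the carbenoid is used in slight excess only and is consumed or decomposed in the cold before any 11 exists, 11 arising only on warming. It needs coupling to outrun protodeboronation, which is favoured because 11 has no β-hydrogen on an sp3 carbon, the wide-bite-angle ligand speeds reductive elimination, and catalyst and bromide are present before the basic mixture is heated. The site on ring A is not decided here but by the position of boron fixed in step 4. The acetal and the trisubstituted alkene are inert to carbenoid, base and palladium, and the bridge is made without a furylmethyl cation, halide or carbinol.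

Step 6
Reactants: 12 4-[(3E)-5,5-dimethoxy-4-methylpent-3-en-1-yl]-2-(furan-3-ylmethyl)furan
Product: 13 (2E)-5-[5-(furan-3-ylmethyl)furan-3-yl]-2-methylpent-2-enal
Conditions: PPTS (cat.), acetone–H2O (10:1), rt
Reagents that add atoms: water O
Why: Acetal hydrolysis; the allylic oxocarbenium ion forms under very mild acid, so the furans and the bridge are never exposed to strong acid.

Step 7
Reactants: 13 (2E)-5-[5-(furan-3-ylmethyl)furan-3-yl]-2-methylpent-2-enal
Product: 14 2-(furan-3-ylmethyl)-4-[(3E,5E)-6-iodo-4-methylhexa-3,5-dien-1-yl]furan
Conditions: CrCl2, CHI3, THF–1,4-dioxane, 0 °C to rt, dark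
Reagents that add atoms: iodoform IC(I)I
Why: Takai olefination: the geminal dichromium species from iodoform and divalent chromium adds to the aldehyde and eliminates to the E iodoalkene under neutral conditions that should leave the furans and the existing alkene untouched.

Step 8
Reactants: 15 methyl (2S)-3-hydroxy-2-methylpropanoate
Product: 16 methyl (2R)-3-iodo-2-methylpropanoate
Conditions: I2, PPh3, imidazole, CH2Cl2, 0 °C to rt
Reagents that add atoms: iodine II
Why: Appel-type iodination of the primary alcohol; the stereocentre is not touched, and the descriptor changes only because CH2I outranks the ester.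

Step 9
Reactants: 16 methyl (2R)-3-iodo-2-methylpropanoate; 14 2-(furan-3-ylmethyl)-4-[(3E,5E)-6-iodo-4-methylhexa-3,5-dien-1-yl]furan
Product: 18 methyl (2S,4E,6E)-9-[5-(furan-3-ylmethyl)furan-3-yl]-2,6-dimethylnona-4,6-dienoate, via alkylzinc iodide 17 (not isolated)
Conditions: Zn dust (activated with BrCH2CH2Br and Me3SiCl), DMF, rt; then 14, Pd2(dba)3 (cat.), P(o-tol)3, rt to 40 °C
Reagents that add atoms: none
Why: Negishi coupling: zinc inserts into the C–I bond to give the ester-chelated alkylzinc 17, which transmetalates to the dienylpalladium iodide; reductive elimination should form C8–C9 with retention of both alkene geometries and without disturbing the centre β to zinc.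

Step 10
Reactants: 18 methyl (2S,4E,6E)-9-[5-(furan-3-ylmethyl)furan-3-yl]-2,6-dimethylnona-4,6-dienoate
Product: 20 4-[(3E,5E,8S)-4,8-dimethyldeca-3,5-dien-9-yn-1-yl]-2-(furan-3-ylmethyl)furan, via aldehyde 19 (not isolated)
Conditions: i-Bu2AlH (1.1 equiv), CH2Cl2, −78 °C; then MeOH, K2CO3, dimethyl (1-diazo-2-oxopropyl)phosphonate, −78 °C to rt
Reagents that add atoms: dimethyl (1-diazo-2-oxopropyl)phosphonate COP(=O)(OC)C(=[N+]=[N-])C(C)=O
Why: The aluminium hemiacetal formed at low temperature releases aldehyde 19 on methanolysis, and Seyferth–Gilbert homologation with the Ohira–Bestmann reagent converts it in the same flask into the terminal alkyne; not isolating the α-branched aldehyde should limit epimerisation at C7.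

Step 11
Reactants: 20 4-[(3E,5E,8S)-4,8-dimethyldeca-3,5-dien-9-yn-1-yl]-2-(furan-3-ylmethyl)furan; 21 N-methoxy-N-methylpropanamide
Product: 23 (6S,8E,10E)-13-[5-(furan-3-ylmethyl)furan-3-yl]-6,10-dimethyltrideca-8,10-dien-4-yn-3-one, via lithium acetylide 22 (not isolated)
Conditions: n-BuLi (1.0 equiv), THF, −78 °C; then 21, −78 to 0 °C; cold saturated aqueous NH4Cl
Reagents that add atoms: none
Why: Acylation of a lithium acetylide with a Weinreb amide; the chelated tetrahedral intermediate prevents a second addition, and the cold acidic quench keeps the released amine from adding to the ynone.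

Step 12
Reactants: 23 (6S,8E,10E)-13-[5-(furan-3-ylmethyl)furan-3-yl]-6,10-dimethyltrideca-8,10-dien-4-yn-3-one
Product: 25 (5Z)-5-{(2S,4E,6E)-9-[5-(furan-3-ylmethyl)furan-3-yl]-2,6-dimethylnona-4,6-dien-1-ylidene}-4-hydroxy-3-methylfuran-2(5H)-one, via beta-keto carboxylate 24 (not isolated)
Conditions: AgOAc (10 mol%), DBU, CO2 (1.0 MPa), MeCN, rt; then cold aqueous citric acid
Reagents that add atoms: carbon dioxide O=C=O
Why: Silver-catalysed carboxylative cyclisation of a conjugated ynone: DBU and CO2 carboxylate the α-methylene of the ethyl ketone reversibly to 24, whose carboxylate oxygen attacks the silver-bound alkyne 5-exo-dig at C5 anti to the metal; protodemetalation should give the Z-ylidene and enolisation the tetronic acid.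

## Compound list

1 | 3-bromofuran | Brc1ccoc1 | starting material
2 | prop-2-en-1-ol (allyl alcohol) | C=CCO | starting material
3 | 3-(furan-3-yl)propanal | O=CCCc1ccoc1 | intermediate
4 | 2-(triphenylphosphoranylidene)propanal | CC(C=O)=P(c1ccccc1)(c1ccccc1)c1ccccc1 | starting material
5 | (2E)-5-(furan-3-yl)-2-methylpent-2-enal | O=C/C(C)=C/CCc1ccoc1 | intermediate
6 | 3-[(3E)-5,5-dimethoxy-4-methylpent-3-en-1-yl]furan | COC(OC)/C(C)=C/CCc1ccoc1 | intermediate
7 | bis(pinacolato)diboron | CC1(C)OB(OC1(C)C)B1OC(C)(C)C(C)(C)O1 | starting material
8 | 2-{4-[(3E)-5,5-dimethoxy-4-methylpent-3-en-1-yl]furan-2-yl}-4,4,5,5-tetramethyl-1,3,2-dioxaborolane | COC(OC)/C(C)=C/CCc1coc(B2OC(C)(C)C(C)(C)O2)c1 | intermediate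
9 | bromochloromethane | ClCBr | starting material
10 | lithium (chloromethyl){4-[(3E)-5,5-dimethoxy-4-methylpent-3-en-1-yl]furan-2-yl}(pinacolato)borate | [Li+].COC(OC)/C(C)=C/CCc1coc([B-]2(CCl)OC(C)(C)C(C)(C)O2)c1 | intermediate
11 | 2-({4-[(3E)-5,5-dimethoxy-4-methylpent-3-en-1-yl]furan-2-yl}methyl)-4,4,5,5-tetramethyl-1,3,2-dioxaborolane | COC(OC)/C(C)=C/CCc1coc(CB2OC(C)(C)C(C)(C)O2)c1 | intermediate
12 | 4-[(3E)-5,5-dimethoxy-4-methylpent-3-en-1-yl]-2-(furan-3-ylmethyl)furan | COC(OC)/C(C)=C/CCc1coc(Cc2ccoc2)c1 | intermediate
13 | (2E)-5-[5-(furan-3-ylmethyl)furan-3-yl]-2-methylpent-2-enal | O=C/C(C)=C/CCc1coc(Cc2ccoc2)c1 | intermediate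
14 | 2-(furan-3-ylmethyl)-4-[(3E,5E)-6-iodo-4-methylhexa-3,5-dien-1-yl]furan | I/C=C/C(C)=C/CCc1coc(Cc2ccoc2)c1 | intermediate
15 | methyl (2S)-3-hydroxy-2-methylpropanoate | COC(=O)[C@@H](C)CO | starting material
16 | methyl (2R)-3-iodo-2-methylpropanoate | COC(=O)[C@@H](C)CI | intermediate
17 | iodo[(2R)-3-methoxy-2-methyl-3-oxopropyl]zinc | COC(=O)[C@@H](C)C[Zn]I | intermediate
18 | methyl (2S,4E,6E)-9-[5-(furan-3-ylmethyl)furan-3-yl]-2,6-dimethylnona-4,6-dienoate | COC(=O)[C@@H](C)C/C=C/C(C)=C/CCc1coc(Cc2ccoc2)c1 | intermediate
19 | (2S,4E,6E)-9-[5-(furan-3-ylmethyl)furan-3-yl]-2,6-dimethylnona-4,6-dienal | O=C[C@@H](C)C/C=C/C(C)=C/CCc1coc(Cc2ccoc2)c1 | intermediate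
20 | 4-[(3E,5E,8S)-4,8-dimethyldeca-3,5-dien-9-yn-1-yl]-2-(furan-3-ylmethyl)furan | C#C[C@@H](C)C/C=C/C(C)=C/CCc1coc(Cc2ccoc2)c1 | intermediate
21 | N-methoxy-N-methylpropanamide | CCC(=O)N(C)OC | starting material
22 | lithium acetylide of 20, {(3S,5E,7E)-10-[5-(furan-3-ylmethyl)furan-3-yl]-3,7-dimethyldeca-5,7-dien-1-yn-1-yl}lithium | [Li]C#C[C@@H](C)C/C=C/C(C)=C/CCc1coc(Cc2ccoc2)c1 | intermediate
23 | (6S,8E,10E)-13-[5-(furan-3-ylmethyl)furan-3-yl]-6,10-dimethyltrideca-8,10-dien-4-yn-3-one | CCC(=O)C#C[C@@H](C)C/C=C/C(C)=C/CCc1coc(Cc2ccoc2)c1 | intermediate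
24 | (6S,8E,10E)-13-[5-(furan-3-ylmethyl)furan-3-yl]-2,6,10-trimethyl-3-oxotrideca-8,10-dien-4-ynoic acid (formed as its DBU salt, both C2 epimers) | CC(C(=O)O)C(=O)C#C[C@@H](C)C/C=C/C(C)=C/CCc1coc(Cc2ccoc2)c1 | intermediate
25 | (5Z)-5-{(2S,4E,6E)-9-[5-(furan-3-ylmethyl)furan-3-yl]-2,6-dimethylnona-4,6-dien-1-ylidene}-4-hydroxy-3-methylfuran-2(5H)-one | CC1=C(O)/C(=C/[C@@H](C)C/C=C/C(C)=C/CCc2coc(Cc3ccoc3)c2)OC1=O | target

## Step count and risks

Total: 12 steps. Longest linear sequence: 11 steps (steps 1 to 7 and 9 to 12, from 1); step 8 is a one-step branch.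

**Step 5 (key step, proposed new method).** The most likely failure is hydrolytic loss of boron from furylmethyl boronate 11 before transmetalation, because the electron-rich ring is easily protonated at the boron-bearing position's neighbour. A second failure is incomplete capture of the carbenoid, if n-BuLi adds to boron or LiCH2Cl decomposes first. The fallback uses known chemistry, sets out from 8 and returns at 12. It is a Suzuki–Miyaura coupling of 8 with 3-(bromomethyl)furan F1 (from commercial furan-3-ylmethanol and PBr3, used at once) under Pd(PPh3)4 and aqueous K3PO4 in THF at 60 °C. The bridge carbon then arrives with ring B, and the ring A C2–CH2 bond is still made from the same C–B bond.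

**Step 12.** The most likely failure is loss of configuration at C7 by γ-deprotonation of the ynone with DBU (ynone–allenone isomerisation) before the carboxylate closes. Closure in the 6-endo sense is a second possibility. The fallback sets out from 18 and returns at 25:
- Reduction with i-Bu2AlH gives 19, which is isolated.
- Aldol addition of the lithium enolate (LDA, THF, −78 °C) of 4-methoxy-3-methylfuran-2(5H)-one F2 gives 5-{(2S,4E,6E)-9-[5-(furan-3-ylmethyl)furan-3-yl]-1-hydroxy-2,6-dimethylnona-4,6-dien-1-yl}-4-methoxy-3-methylfuran-2(5H)-one F3. F2 is made from commercial 4-hydroxy-3-methylfuran-2(5H)-one with dimethyl sulfate and K2CO3.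
- MsCl and Et3N give the methanesulfonate of the aldol adduct F4.
- DBU eliminates it to (5Z)-5-{(2S,4E,6E)-9-[5-(furan-3-ylmethyl)furan-3-yl]-2,6-dimethylnona-4,6-dien-1-ylidene}-4-methoxy-3-methylfuran-2(5H)-one F5, the Z isomer being the less crowded one.
- LiCl in DMSO at 100 °C cleaves the methyl ether to 25.

**Step 4.** The most likely failure is incomplete site selectivity, with some borylation next to the chain or at both α-positions, because a primary alkyl group shields its neighbour only moderately. The fallback blocks that position, sets out from 6 and returns at 12: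
- NBS in DMF at −20 °C brominates the more electron-rich α-position to give 2-bromo-3-[(3E)-5,5-dimethoxy-4-methylpent-3-en-1-yl]furan F6.
- n-BuLi and then Me3SiCl give {3-[(3E)-5,5-dimethoxy-4-methylpent-3-en-1-yl]furan-2-yl}(trimethyl)silane F7.
- Borylation as in step 4 can now occur only at the one free α-position and gives 2-{4-[(3E)-5,5-dimethoxy-4-methylpent-3-en-1-yl]-5-(trimethylsilyl)furan-2-yl}-4,4,5,5-tetramethyl-1,3,2-dioxaborolane F8.
- The conditions of step 5 lead through the lithium chloromethyl borate complex F9 and the silylated furylmethyl pinacol boronate F10 to {3-[(3E)-5,5-dimethoxy-4-methylpent-3-en-1-yl]-5-(furan-3-ylmethyl)furan-2-yl}(trimethyl)silane F11.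
- Bu4NF in THF at 50 °C removes the silyl group to give 12.

**Step 10.** The most likely failure is partial epimerisation at C7 by enolisation of the α-branched aldehyde in basic methanol, or over-reduction of the ester. The fallback sets out from 18 and returns at 23:
- LiAlH4 gives (2S,4E,6E)-9-[5-(furan-3-ylmethyl)furan-3-yl]-2,6-dimethylnona-4,6-dien-1-ol F12.
- Dess–Martin periodinane gives 19, used at once.
- CBr4, PPh3 and Et3N give 4-[(3E,5E,8S)-10,10-dibromo-4,8-dimethyldeca-3,5,9-trien-1-yl]-2-(furan-3-ylmethyl)furan F13 (Corey–Fuchs reaction, no alkoxide base).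
- Two equivalents of n-BuLi at −78 °C convert F13 directly into acetylide 22, which is quenched with 21 to give 23.

**Step 1.** The most likely failure is sluggish oxidative addition of the electron-rich bromofuran without a ligand, and loss of regiocontrol in the insertion (branched aldehyde, allylic alcohol isomers). The fallback sets out from 1 and returns at 3:
- Hydroboration of commercial acrolein diethyl acetal with 9-BBN-H gives 9-(3,3-diethoxypropyl)-9-borabicyclo[3.3.1]nonane F14.
- This is coupled in the same flask with 1 (Pd(dppf)Cl2, aqueous K3PO4, THF, 65 °C) to give 3-(3,3-diethoxypropyl)furan F15.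
- Aqueous acetic acid in THF releases 3.

## Further compounds

F1 | step 5 | 3-(bromomethyl)furan | BrCc1ccoc1
F2 | step 12 | 4-methoxy-3-methylfuran-2(5H)-one | COC1=C(C)C(=O)OC1
F3 | step 12 | 5-{(2S,4E,6E)-9-[5-(furan-3-ylmethyl)furan-3-yl]-1-hydroxy-2,6-dimethylnona-4,6-dien-1-yl}-4-methoxy-3-methylfuran-2(5H)-one | COC1=C(C)C(=O)OC1C(O)[C@@H](C)C/C=C/C(C)=C/CCc1coc(Cc2ccoc2)c1
F4 | step 12 | (2S,4E,6E)-9-[5-(furan-3-ylmethyl)furan-3-yl]-1-(3-methoxy-4-methyl-5-oxo-2,5-dihydrofuran-2-yl)-2,6-dimethylnona-4,6-dien-1-yl methanesulfonate | COC1=C(C)C(=O)OC1C(OS(C)(=O)=O)[C@@H](C)C/C=C/C(C)=C/CCc1coc(Cc2ccoc2)c1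
F5 | step 12 | (5Z)-5-{(2S,4E,6E)-9-[5-(furan-3-ylmethyl)furan-3-yl]-2,6-dimethylnona-4,6-dien-1-ylidene}-4-methoxy-3-methylfuran-2(5H)-one | COC1=C(C)C(=O)O/C1=C\[C@@H](C)C/C=C/C(C)=C/CCc1coc(Cc2ccoc2)c1
F6 | step 4 | 2-bromo-3-[(3E)-5,5-dimethoxy-4-methylpent-3-en-1-yl]furan | COC(OC)/C(C)=C/CCc1ccoc1Br
F7 | step 4 | {3-[(3E)-5,5-dimethoxy-4-methylpent-3-en-1-yl]furan-2-yl}(trimethyl)silane | COC(OC)/C(C)=C/CCc1ccoc1[Si](C)(C)C
F8 | step 4 | 2-{4-[(3E)-5,5-dimethoxy-4-methylpent-3-en-1-yl]-5-(trimethylsilyl)furan-2-yl}-4,4,5,5-tetramethyl-1,3,2-dioxaborolane | COC(OC)/C(C)=C/CCc1cc(B2OC(C)(C)C(C)(C)O2)oc1[Si](C)(C)C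
F9 | step 4 | lithium (chloromethyl){4-[(3E)-5,5-dimethoxy-4-methylpent-3-en-1-yl]-5-(trimethylsilyl)furan-2-yl}(pinacolato)borate | [Li+].COC(OC)/C(C)=C/CCc1cc([B-]2(CCl)OC(C)(C)C(C)(C)O2)oc1[Si](C)(C)C
F10 | step 4 | 2-({4-[(3E)-5,5-dimethoxy-4-methylpent-3-en-1-yl]-5-(trimethylsilyl)furan-2-yl}methyl)-4,4,5,5-tetramethyl-1,3,2-dioxaborolane | COC(OC)/C(C)=C/CCc1cc(CB2OC(C)(C)C(C)(C)O2)oc1[Si](C)(C)C
F11 | step 4 | {3-[(3E)-5,5-dimethoxy-4-methylpent-3-en-1-yl]-5-(furan-3-ylmethyl)furan-2-yl}(trimethyl)silane | COC(OC)/C(C)=C/CCc1cc(Cc2ccoc2)oc1[Si](C)(C)C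
F12 | step 10 | (2S,4E,6E)-9-[5-(furan-3-ylmethyl)furan-3-yl]-2,6-dimethylnona-4,6-dien-1-ol | OC[C@@H](C)C/C=C/C(C)=C/CCc1coc(Cc2ccoc2)c1
F13 | step 10 | 4-[(3E,5E,8S)-10,10-dibromo-4,8-dimethyldeca-3,5,9-trien-1-yl]-2-(furan-3-ylmethyl)furan | BrC(Br)=C[C@@H](C)C/C=C/C(C)=C/CCc1coc(Cc2ccoc2)c1
F14 | step 1 | 9-(3,3-diethoxypropyl)-9-borabicyclo[3.3.1]nonane | CCOC(CCB1C2CCCC1CCC2)OCC
F15 | step 1 | 3-(3,3-diethoxypropyl)furan | CCOC(CCc1ccoc1)OCC
A1 | alternative 1 | (5Z)-5-[(2R)-3-{[tert-butyl(dimethyl)silyl]oxy}-2-methylpropylidene]-4-methoxy-3-methylfuran-2(5H)-one | COC1=C(C)C(=O)O/C1=C\[C@@H](C)CO[Si](C)(C)C(C)(C)C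
A2 | alternative 1 | 4-[(2R)-3-{[tert-butyl(dimethyl)silyl]oxy}-2-methylpropyl]-4-hydroxy-3-methoxy-2-methylcyclobut-2-en-1-one | COC1=C(C)C(=O)C1(O)C[C@@H](C)CO[Si](C)(C)C(C)(C)C
A3 | alternative 2 | (3E,5E,8S)-4,8-dimethyl-10-[tri(propan-2-yl)silyl]deca-3,5-dien-9-yn-1-ol | CC(C)[Si](C(C)C)(C(C)C)C#C[C@@H](C)C/C=C/C(C)=C/CCO
A4 | alternative 2 | [(3S,5E)-3-methyloct-5-ene-1,7-diyn-1-yl]tri(propan-2-yl)silane | CC(C)[Si](C(C)C)(C(C)C)C#C[C@@H](C)C/C=C/C#C
A5 | alternative 2 | oxirane | C1CO1
A6 | alternative 3 | 4-(but-3-en-1-yl)-2-(furan-3-ylmethyl)furan | C=CCCc1coc(Cc2ccoc2)c1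
A7 | alternative 3 | (2Z)-2-(but-3-en-1-yl)-5-(furan-3-yl)pent-2-en-4-yn-1-ol | OC/C(CCC=C)=C\C#Cc1ccoc1
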